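## Retrosynthetic overview

1. Feature: the core is a bicyclo[3.2.1]octane (six-membered ring C1–C8–C7–C6–C5–C9, five-membered ring C1–C2–C3–C5–C9). The carbinol carbon C3 carries one oxygen and two acyl carbons, the ring ketone C2 and the exocyclic side-chain carbonyl, so C3 is a masked symmetric 2-silyloxymalonyl unit on C5.
2. Side chain last: Z-enone from the ynone (Lindlar), ynone from the exo C3 chlorocarbonyl group and silyl-protected 2-methylbut-3-yn-2-ol (acyl Sonogashira), then desilylation.
3. Key disconnection C1–C2: the magnesium enolate of the C9/isobutyryl β-diketone acylates through C1 one of the two diastereotopic acid chlorides of the C5 silyloxymalonyl dichloride. This closes the five-membered ring (second ring) and sets C1 and C3.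
4. Precursor: quaternary C5 by aldol addition of the C5 dienolate to dimethyl ketomalonate anti to the C7 prenyl group; C8 gem-dimethyl and C1 isobutyryl by methyl conjugate addition, aldol addition and oxidation.
5. Six-membered ring first: organocatalytic Michael addition of 5-methylhex-4-enal to methyl vinyl ketone (sets C7), then aldol condensation.

Key step: step 12

Assumption: 5-methylhex-4-enal (1) and dimethyl ketomalonate (10, anhydrous keto form) are taken as catalogue reagents; the methyl esters are chosen because they survive the organocopper step and can be cleaved at the methyl carbon despite the crowded carbonyl groups.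

Locants C1–C3 and C5–C9 in names and text are those of the overview (there is no C4).

## Route

Step 1
Reactants: 1 5-methylhex-4-enal; 2 but-3-en-2-one (methyl vinyl ketone)
Product: 3 (2S)-2-(3-methylbut-2-en-1-yl)-5-oxohexanal
Conditions: (S)-2-[methoxy(diphenyl)methyl]pyrrolidine (5 mol %), ethyl 3,4-dihydroxybenzoate (20 mol %), neat, 4 °C
Reagents that add atoms: none
Why: Enamine-catalysed asymmetric Michael addition in which the diphenyl(methoxy)methyl group shields one face of the anti-enamine of 1, so that the enone should add to the open face and set the future C7 (S in 3, R in the target).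

Step 2
Reactants: 3 (2S)-2-(3-methylbut-2-en-1-yl)-5-oxohexanal
Product: 4 (4S)-4-(3-methylbut-2-en-1-yl)cyclohex-2-en-1-one
Conditions: LiOH, iPrOH, rt
Reagents that add atoms: none
Why: Intramolecular aldol condensation of the methyl ketone onto the aldehyde closes the six-membered ring (C1–C8 bond) under mild base, and the stereocentre becomes the γ-carbon C7 of the enone.

Step 3
Reactants: 4 (4S)-4-(3-methylbut-2-en-1-yl)cyclohex-2-en-1-one
Product: 5 trimethyl{[(3S,4S)-3-methyl-4-(3-methylbut-2-en-1-yl)cyclohex-1-en-1-yl]oxy}silane (methyl trans to prenyl)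
Conditions: Me2CuLi, Me3SiCl, THF, −78 °C
Reagents that add atoms: lithium dimethylcuprate, [Li+].C[Cu-]C; chlorotrimethylsilane, C[Si](C)(C)Cl
Why: Silyl chloride-accelerated Gilman conjugate addition places the first methyl group on C8 anti to the C7 prenyl group and traps the enolate regiospecifically as the C1=C9 silyl enol ether.

Step 4
Reactants: 5 trimethyl{[(3S,4S)-3-methyl-4-(3-methylbut-2-en-1-yl)cyclohex-1-en-1-yl]oxy}silane
Product: 6 (4S)-3-methyl-4-(3-methylbut-2-en-1-yl)cyclohex-2-en-1-one
Conditions: Pd(OAc)2 (1 equiv), MeCN, rt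
Reagents that add atoms: none
Why: Saegusa–Ito oxidation, in which the palladium enolate at C1 loses the C8 hydrogen by β-hydride elimination, restores the enone with the C8 methyl group in place and leaves C7 untouched.

Step 5
Reactants: 6 (4S)-3-methyl-4-(3-methylbut-2-en-1-yl)cyclohex-2-en-1-one; 7 1-bromo-3-methylbut-2-ene (prenyl bromide)
Product: 9 (4R)-3-methyl-4,6-bis(3-methylbut-2-en-1-yl)cyclohex-2-en-1-one (mixture of C6 epimers; ring C6 is C5 of the overview), via lithium dienolate 8 (not isolated)
Conditions: LiN(iPr)2, THF, −78 °C; then 7, −78 → 0 °C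
Reagents that add atoms: none
Why: Kinetic α′-deprotonation of the enone gives the cross-conjugated dienolate 8, which is C-alkylated by the allylic bromide at C5 (Stork-type enone α′-alkylation); the C5 configuration is immaterial because C5 is enolised again in step 6.

Step 6
Reactants: 9 (4R)-3-methyl-4,6-bis(3-methylbut-2-en-1-yl)cyclohex-2-en-1-one; 10 dimethyl 2-oxopropanedioate (dimethyl ketomalonate)
Product: 12 dimethyl 2-hydroxy-2-[(1S,5R)-4-methyl-1,5-bis(3-methylbut-2-en-1-yl)-2-oxocyclohex-3-en-1-yl]propanedioate, via lithium dienolate 11 (not isolated)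
Conditions: LiN(iPr)2, THF, −78 °C; then 10, −78 °C; AcOH quench at −78 °C
Reagents that add atoms: none
Why: Aldol addition of the tetrasubstituted lithium dienolate 11 to the non-enolisable keto carbonyl of 10 forms the C3–C5 bond, and because the C7 prenyl group sits pseudo-axial (allylic strain with the C8 methyl group) and covers one face of C5, the electrophile should enter anti to it and set the quaternary C5 with the malonyl unit trans to the C7 prenyl group, the cold acetic acid quench forestalling retro-aldol cleavage.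

Step 7
Reactants: 12 dimethyl 2-hydroxy-2-[(1S,5R)-4-methyl-1,5-bis(3-methylbut-2-en-1-yl)-2-oxocyclohex-3-en-1-yl]propanedioate
Product: 13 dimethyl 2-[(1S,5R)-4-methyl-1,5-bis(3-methylbut-2-en-1-yl)-2-oxocyclohex-3-en-1-yl]-2-[(triethylsilyl)oxy]propanedioate
Conditions: Et3SiOTf, 2,6-lutidine, CH2Cl2, −78 → 0 °C
Reagents that add atoms: triethylsilyl trifluoromethanesulfonate, CC[Si](CC)(CC)OS(=O)(=O)C(F)(F)F
Why: Silyl triflate O-silylation of the hindered tertiary alcohol removes the retro-aldol pathway and protects the future C3 oxygen as a triethylsilyl ether that should survive the basic and oxidative steps ahead.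

Step 8
Reactants: 13 dimethyl 2-[(1S,5R)-4-methyl-1,5-bis(3-methylbut-2-en-1-yl)-2-oxocyclohex-3-en-1-yl]-2-[(triethylsilyl)oxy]propanedioate; 14 2-methylpropanal
Product: 16 dimethyl 2-[(1S,5R)-3-(1-hydroxy-2-methylpropyl)-4,4-dimethyl-1,5-bis(3-methylbut-2-en-1-yl)-2-oxocyclohexyl]-2-[(triethylsilyl)oxy]propanedioate (mixture at ring C3 and the carbinol carbon), via bromomagnesium enolate 15 (not isolated)
Conditions: MeMgBr, CuBr·SMe2 (20 mol %), THF, −40 °C; then 14, −78 °C
Reagents that add atoms: methylmagnesium bromide, C[Mg]Br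
Why: Copper-catalysed conjugate addition of the methyl Grignard reagent to the β,β-disubstituted enone creates the C8 gem-dimethyl group and the regiodefined enolate 15, which undergoes aldol addition to 14 at C1; the two new stereocentres are erased by the oxidation and enolisation that follow.

Step 9
Reactants: 16 dimethyl 2-[(1S,5R)-3-(1-hydroxy-2-methylpropyl)-4,4-dimethyl-1,5-bis(3-methylbut-2-en-1-yl)-2-oxocyclohexyl]-2-[(triethylsilyl)oxy]propanedioate
Product: 17 dimethyl 2-[2-hydroxy-4,4-dimethyl-1,5-bis(3-methylbut-2-en-1-yl)-3-(2-methylpropanoyl)cyclohex-2-en-1-yl]-2-[(triethylsilyl)oxy]propanedioate (enol tautomer of the C9/isobutyryl β-diketone; C5 and C7 as in 13)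
Conditions: Dess–Martin periodinane, CH2Cl2, 0 °C → rt
Reagents that add atoms: none
Why: Dess–Martin oxidation of the β-hydroxy ketone gives the β-diketone without touching the alkenes, the esters or the silyl ether.

Step 10
Reactants: 17 dimethyl ester of the C5 silyloxymalonyl β-diketone
Product: 18 2-[2-hydroxy-4,4-dimethyl-1,5-bis(3-methylbut-2-en-1-yl)-3-(2-methylpropanoyl)cyclohex-2-en-1-yl]-2-[(triethylsilyl)oxy]propanedioic acid (C5 and C7 as in 13)
Conditions: n-PrSLi (excess), HMPA, rt; then dilute aq. HCl to pH 4, 0 °C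
Reagents that add atoms: none
Why: Thiolate SN2 demethylation (Bartlett–Johnson ester cleavage) attacks the methyl carbon, so the crowding of the two ester carbonyl groups is irrelevant, and the β-diketone is held as its unreactive enolate during the reaction.

Step 11
Reactants: 18 C5 silyloxymalonic acid of the β-diketone
Product: 19 2-[2-hydroxy-4,4-dimethyl-1,5-bis(3-methylbut-2-en-1-yl)-3-(2-methylpropanoyl)cyclohex-2-en-1-yl]-2-[(triethylsilyl)oxy]propanedioyl dichloride (C5 silyloxymalonyl dichloride, enol form; C5 and C7 as in 13)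
Conditions: 1-chloro-N,N,2-trimethylprop-1-en-1-amine (2.1 equiv), CH2Cl2, 0 °C; concentrated and used crude
Reagents that add atoms: 1-chloro-N,N,2-trimethylprop-1-en-1-amine (Ghosez reagent), CC(C)=C(Cl)N(C)C
Why: The α-chloroenamine converts both carboxylic acids into acid chlorides under neutral conditions without free HCl, so the prenyl alkenes and the silyl ether are spared, and the hindered hydrogen-bonded enol should react far more slowly than the acids.

Step 12
Reactants: 19 C5 silyloxymalonyl dichloride of the β-diketone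
Product: 21 (1R,3R,5S,7R)-8,8-dimethyl-1-(2-methylpropanoyl)-5,7-bis(3-methylbut-2-en-1-yl)-2,9-dioxo-3-[(triethylsilyl)oxy]bicyclo[3.2.1]octane-3-carbonyl chloride (silyloxy endo, chlorocarbonyl exo), via chloromagnesium enolate 20 (not isolated)
Conditions: MgCl2 (2 equiv), Et3N (2.5 equiv), MeCN/CH2Cl2, 0.005 M, −20 °C → rt; filtered and concentrated under argon
Reagents that add atoms: none
Why: Proposed new method: MgCl2/Et3N turns the C9/isobutyryl β-diketone into the chelated magnesium enolate 20, whose C1 adds to one of the two diastereotopic chlorocarbonyl groups on C3 and expels chloride, an addition–elimination that is irreversible because the C1 triketone formed cannot enolise and C3 carries no hydrogen for a ketene or epimerisation pathway; the closest known chemistry is the intramolecular C-acylation that ends the Effenberger malonyl dichloride annulation and the MgCl2/Et3N C-acylation of 1,3-dicarbonyl compounds, but neither a choice between two diastereotopic acyl chlorides nor this five-membered bridging closure at a hindered C1 has been shown. The five-membered ring C1–C2–C3–C5–C9 closes in a 5-exo-trig mode at the acyl carbon (5-(enolendo)-exo-trig with respect to the C1=C9 enolate), which is geometrically possible only from the half-chair that carries the C3 unit pseudo-axial on C5, the conformer that also keeps both prenyl groups equatorial. In that conformer the acyl carbon lies over the C1 lobe of the enolate and out of reach of the in-plane C9 oxygen, which together with chelation of both oxygens by magnesium should favour C- over O-acylation. C1 is set by the tether, since the new bond can only form on the ring face that bears the C5–C3 bond fixed in step 6. C3 is set by the choice of acyl group: in the product-like transition state one spectator substituent lies endo under the axial C7 hydrogen and the other exo beside the C9 carbonyl, and the silyloxy group, attached through one small oxygen with its ethyl groups turned outwards, should accept the endo site more readily than the wider planar chlorocarbonyl group, which gives the C3–O bond endo as in the target. The step therefore needs C- over O-acylation and endo-oxygen over endo-acyl selection, with high dilution against intermolecular acylation; the first rests on the pseudo-axial arm and the chelate, the second on the size difference of the two spectator groups in the endo pocket.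

Step 13
Reactants: 22 2-methylbut-3-yn-2-ol
Product: 23 triethyl[(2-methylbut-3-yn-2-yl)oxy]silane
Conditions: Et3SiOTf, 2,6-lutidine, CH2Cl2, 0 °C
Reagents that add atoms: triethylsilyl trifluoromethanesulfonate, CC[Si](CC)(CC)OS(=O)(=O)C(F)(F)F
Why: Silyl triflate silylation masks the tertiary propargylic hydroxyl group for the acylation and semi-hydrogenation steps, so that both silyl ethers can be removed together at the end.

Step 14
Reactants: 21 bicyclic trione with exo C3 chlorocarbonyl group; 23 triethyl[(2-methylbut-3-yn-2-yl)oxy]silane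
Product: 24 (1R,3S,5S,7R)-8,8-dimethyl-3-{4-methyl-4-[(triethylsilyl)oxy]pent-2-ynoyl}-1-(2-methylpropanoyl)-5,7-bis(3-methylbut-2-en-1-yl)-3-[(triethylsilyl)oxy]bicyclo[3.2.1]octane-2,9-dione
Conditions: PdCl2(PPh3)2 (3 mol %), CuI (6 mol %), Et3N, THF, rt
Reagents that add atoms: none
Why: Acyl Sonogashira coupling, in which zerovalent palladium inserts into the C–Cl bond of the acid chloride and the copper acetylide of 23 transmetallates, gives the ynone; C3 has no hydrogen, so no ketene can form, and tertiary acid chlorides such as pivaloyl chloride are established substrates.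

Step 15
Reactants: 24 bis-silyl ynone
Product: 25 (1R,3S,5S,7R)-8,8-dimethyl-3-{(2Z)-4-methyl-4-[(triethylsilyl)oxy]pent-2-enoyl}-1-(2-methylpropanoyl)-5,7-bis(3-methylbut-2-en-1-yl)-3-[(triethylsilyl)oxy]bicyclo[3.2.1]octane-2,9-dione
Conditions: H2 (1 atm), Lindlar catalyst (Pd/CaCO3 poisoned with Pb(OAc)2), quinoline, EtOAc, rt
Reagents that add atoms: none
Why: Lindlar semi-hydrogenation delivers hydrogen syn to the alkyne and should stop at the Z-enone, while the trisubstituted prenyl alkenes are not reduced on the poisoned catalyst.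

Step 16
Reactants: 25 bis-silyl Z-enone
Product: 26 (1R,3S,5S,7R)-3-hydroxy-3-[(2Z)-4-hydroxy-4-methylpent-2-enoyl]-8,8-dimethyl-1-(2-methylpropanoyl)-5,7-bis(3-methylbut-2-en-1-yl)bicyclo[3.2.1]octane-2,9-dione (CNP0190794.1)
Conditions: HF·pyridine, pyridine, THF, 0 °C → rt
Reagents that add atoms: none
Why: Buffered HF·pyridine cleaves both tertiary triethylsilyl ethers under mildly acidic conditions, which avoids the base-induced retro-Claisen and α-ketol pathways open to the α-hydroxy β-diketone.

## Compound list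

1 | 5-methylhex-4-enal | CC(C)=CCCC=O | starting material
2 | but-3-en-2-one (methyl vinyl ketone) | CC(=O)C=C | starting material
3 | (2S)-2-(3-methylbut-2-en-1-yl)-5-oxohexanal | CC(C)=CC[C@@H](C=O)CCC(C)=O | intermediate
4 | (4S)-4-(3-methylbut-2-en-1-yl)cyclohex-2-en-1-one | CC(C)=CC[C@@H]1CCC(=O)C=C1 | intermediate
5 | trimethyl{[(3S,4S)-3-methyl-4-(3-methylbut-2-en-1-yl)cyclohex-1-en-1-yl]oxy}silane | CC(C)=CC[C@@H]1CCC(O[Si](C)(C)C)=C[C@H]1C | intermediate
6 | (4S)-3-methyl-4-(3-methylbut-2-en-1-yl)cyclohex-2-en-1-one | CC(C)=CC[C@@H]1CCC(=O)C=C1C | intermediate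
7 | 1-bromo-3-methylbut-2-ene (prenyl bromide) | CC(C)=CCBr | starting material
8 | lithium dienolate of 6 (cross-conjugated, C5=C9) | CC(C)=CC[C@@H]1CC=C(O[Li])C=C1C | intermediate (not isolated)
9 | (4R)-3-methyl-4,6-bis(3-methylbut-2-en-1-yl)cyclohex-2-en-1-one, C6 epimers | CC(C)=CC[C@@H]1CC(CC=C(C)C)C(=O)C=C1C | intermediate
10 | dimethyl 2-oxopropanedioate (dimethyl ketomalonate) | COC(=O)C(=O)C(=O)OC | starting material
11 | lithium dienolate of 9 (tetrasubstituted at C5) | CC(C)=CC[C@@H]1CC(CC=C(C)C)=C(O[Li])C=C1C | intermediate (not isolated)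
12 | dimethyl 2-hydroxy-2-[(1S,5R)-4-methyl-1,5-bis(3-methylbut-2-en-1-yl)-2-oxocyclohex-3-en-1-yl]propanedioate | CC(C)=CC[C@@H]1C[C@@](CC=C(C)C)(C(O)(C(=O)OC)C(=O)OC)C(=O)C=C1C | intermediate
13 | dimethyl 2-[(1S,5R)-4-methyl-1,5-bis(3-methylbut-2-en-1-yl)-2-oxocyclohex-3-en-1-yl]-2-[(triethylsilyl)oxy]propanedioate | CC(C)=CC[C@@H]1C[C@@](CC=C(C)C)(C(O[Si](CC)(CC)CC)(C(=O)OC)C(=O)OC)C(=O)C=C1C | intermediate
14 | 2-methylpropanal | CC(C)C=O | starting material
15 | bromomagnesium C1=C9 enolate of the 8,8-dimethyl ketone derived from 13 | CC(C)=CC[C@@H]1C[C@@](CC=C(C)C)(C(O[Si](CC)(CC)CC)(C(=O)OC)C(=O)OC)C(O[Mg]Br)=CC1(C)C | intermediate (not isolated)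
16 | dimethyl 2-[(1S,5R)-3-(1-hydroxy-2-methylpropyl)-4,4-dimethyl-1,5-bis(3-methylbut-2-en-1-yl)-2-oxocyclohexyl]-2-[(triethylsilyl)oxy]propanedioate, mixture at ring C3 and carbinol carbon | CC(C)=CC[C@@H]1C[C@@](CC=C(C)C)(C(O[Si](CC)(CC)CC)(C(=O)OC)C(=O)OC)C(=O)C(C(O)C(C)C)C1(C)C | intermediate
17 | dimethyl 2-[2-hydroxy-4,4-dimethyl-1,5-bis(3-methylbut-2-en-1-yl)-3-(2-methylpropanoyl)cyclohex-2-en-1-yl]-2-[(triethylsilyl)oxy]propanedioate, enol form, C5 and C7 as in 13 | CC(C)=CC[C@@H]1C[C@@](CC=C(C)C)(C(O[Si](CC)(CC)CC)(C(=O)OC)C(=O)OC)C(O)=C(C(=O)C(C)C)C1(C)C | intermediate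
18 | 2-[2-hydroxy-4,4-dimethyl-1,5-bis(3-methylbut-2-en-1-yl)-3-(2-methylpropanoyl)cyclohex-2-en-1-yl]-2-[(triethylsilyl)oxy]propanedioic acid, C5 and C7 as in 13 | CC(C)=CC[C@@H]1C[C@@](CC=C(C)C)(C(O[Si](CC)(CC)CC)(C(=O)O)C(=O)O)C(O)=C(C(=O)C(C)C)C1(C)C | intermediate
19 | 2-[2-hydroxy-4,4-dimethyl-1,5-bis(3-methylbut-2-en-1-yl)-3-(2-methylpropanoyl)cyclohex-2-en-1-yl]-2-[(triethylsilyl)oxy]propanedioyl dichloride, C5 and C7 as in 13 (key-step precursor) | CC(C)=CC[C@@H]1C[C@@](CC=C(C)C)(C(O[Si](CC)(CC)CC)(C(Cl)=O)C(Cl)=O)C(O)=C(C(=O)C(C)C)C1(C)C | intermediate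
20 | chloromagnesium chelated enolate of 19 | CC(C)=CC[C@@H]1C[C@@](CC=C(C)C)(C(O[Si](CC)(CC)CC)(C(Cl)=O)C(Cl)=O)C(O[Mg]Cl)=C(C(=O)C(C)C)C1(C)C | intermediate (not isolated)
21 | (1R,3R,5S,7R)-8,8-dimethyl-1-(2-methylpropanoyl)-5,7-bis(3-methylbut-2-en-1-yl)-2,9-dioxo-3-[(triethylsilyl)oxy]bicyclo[3.2.1]octane-3-carbonyl chloride, silyloxy endo, chlorocarbonyl exo (key-step product) | CC(C)=CC[C@@H]1C[C@]2(CC=C(C)C)C(=O)[C@@](C(=O)C(C)C)(C(=O)[C@@]2(O[Si](CC)(CC)CC)C(Cl)=O)C1(C)C | intermediate
22 | 2-methylbut-3-yn-2-ol | CC(C)(O)C#C | starting material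
23 | triethyl[(2-methylbut-3-yn-2-yl)oxy]silane | CC[Si](CC)(CC)OC(C)(C)C#C | intermediate
24 | (1R,3S,5S,7R)-8,8-dimethyl-3-{4-methyl-4-[(triethylsilyl)oxy]pent-2-ynoyl}-1-(2-methylpropanoyl)-5,7-bis(3-methylbut-2-en-1-yl)-3-[(triethylsilyl)oxy]bicyclo[3.2.1]octane-2,9-dione | CC(C)=CC[C@@H]1C[C@]2(CC=C(C)C)C(=O)[C@@](C(=O)C(C)C)(C(=O)[C@@]2(O[Si](CC)(CC)CC)C(=O)C#CC(C)(C)O[Si](CC)(CC)CC)C1(C)C | intermediate
25 | (1R,3S,5S,7R)-8,8-dimethyl-3-{(2Z)-4-methyl-4-[(triethylsilyl)oxy]pent-2-enoyl}-1-(2-methylpropanoyl)-5,7-bis(3-methylbut-2-en-1-yl)-3-[(triethylsilyl)oxy]bicyclo[3.2.1]octane-2,9-dione | CC(C)=CC[C@@H]1C[C@]2(CC=C(C)C)C(=O)[C@@](C(=O)C(C)C)(C(=O)[C@@]2(O[Si](CC)(CC)CC)C(=O)/C=C\C(C)(C)O[Si](CC)(CC)CC)C1(C)C | intermediate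
26 | (1R,3S,5S,7R)-3-hydroxy-3-[(2Z)-4-hydroxy-4-methylpent-2-enoyl]-8,8-dimethyl-1-(2-methylpropanoyl)-5,7-bis(3-methylbut-2-en-1-yl)bicyclo[3.2.1]octane-2,9-dione | CC(C)=CC[C@@H]1C[C@]2(CC=C(C)C)C(=O)[C@@](C(=O)C(C)C)(C(=O)[C@@]2(O)C(=O)/C=C\C(C)(C)O)C1(C)C | target

## Step count and risks

Total step count: 16. Longest linear sequence: 15 steps (steps 1–12 and 14–16; step 13 is a one-step side branch).

Steps most likely to fail:

Step 12 (Proposed new method). The acylation may fail to distinguish the two chlorocarbonyl groups or may choose the wrong one, which would invert C3; O-acylation to an enol lactone is a second possible diversion. The fallback uses known chemistry, sets out from 18 and returns at 24, and removes the choice between two acyl groups. Diacid 18 is heated (toluene, 100 °C) to lose one carboxyl group and give the C5 silyloxyacetic acid F1 as a C3 epimer mixture. Ghosez reagent converts it into the mono acid chloride F2, and MgCl2/Et3N under the conditions of step 12 closes the ring with a single acyl group to the bicyclic trione F3, which carries hydrogen and the silyloxy group on C3. LiN(SiMe3)2 (THF, −78 °C) then forms the C2–C3 enolate, the only ring position with an α-hydrogen. This enolate adds to the ynal F4 (from 23 with n-BuLi, then DMF) on the open exo face of the two-carbon bridge, which puts the new carbon exo and the silyloxy group endo in the propargylic alcohol F5. Dess–Martin oxidation of F5 gives ynone 24.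

Step 6. The crowded C3–C5 bond may revert by retro-aldol cleavage, or the ketomalonate may approach syn to the C7 prenyl group. The fallback sets out from 9 and returns at 12, replacing the basic lithium aldol by a Lewis acid Mukaiyama addition. Compound 9 is converted (LiN(iPr)2, Me3SiCl, THF, −78 °C) into the trimethylsilyl dienol ether F6. Addition of F6 to 10 with Cu(OTf)2 (10 mol %, CH2Cl2, −78 °C) proceeds without a free alkoxide through an open transition state that keeps the approach anti to the pseudo-axial C7 prenyl group, and aqueous work-up gives 12.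

Step 14. Oxidative addition of the congested acid chloride to palladium may be slow, so that decarbonylation of the acyl palladium species or amine-induced opening of the triketone competes. The fallback sets out from 21 and returns at 24 without palladium or amine. LiAlH(OtBu)3 (THF, −78 °C) reduces the acid chloride selectively to the aldehyde F7. The lithium acetylide of 23 (n-BuLi, THF, −78 °C) adds to this aldehyde, which is far more reactive than the three hindered ketones, to give the propargylic alcohol F5, and Dess–Martin oxidation returns ynone 24.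

Further compounds
F1 | step 12 | 2-[2-hydroxy-4,4-dimethyl-1,5-bis(3-methylbut-2-en-1-yl)-3-(2-methylpropanoyl)cyclohex-2-en-1-yl]-2-[(triethylsilyl)oxy]acetic acid, C3 epimers | CC(C)=CC[C@@H]1C[C@@](CC=C(C)C)(C(O[Si](CC)(CC)CC)C(=O)O)C(O)=C(C(=O)C(C)C)C1(C)C
F2 | step 12 | 2-[2-hydroxy-4,4-dimethyl-1,5-bis(3-methylbut-2-en-1-yl)-3-(2-methylpropanoyl)cyclohex-2-en-1-yl]-2-[(triethylsilyl)oxy]acetyl chloride, C3 epimers | CC(C)=CC[C@@H]1C[C@@](CC=C(C)C)(C(O[Si](CC)(CC)CC)C(Cl)=O)C(O)=C(C(=O)C(C)C)C1(C)C
F3 | step 12 | 8,8-dimethyl-1-(2-methylpropanoyl)-5,7-bis(3-methylbut-2-en-1-yl)-3-[(triethylsilyl)oxy]bicyclo[3.2.1]octane-2,9-dione, C3 epimers | CC(C)=CC[C@@H]1C[C@]2(CC=C(C)C)C(=O)[C@@](C(=O)C(C)C)(C(=O)C2O[Si](CC)(CC)CC)C1(C)C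
F4 | step 12 | 4-methyl-4-[(triethylsilyl)oxy]pent-2-ynal | CC[Si](CC)(CC)OC(C)(C)C#CC=O
F5 | step 12 | 3-{1-hydroxy-4-methyl-4-[(triethylsilyl)oxy]pent-2-yn-1-yl}-8,8-dimethyl-1-(2-methylpropanoyl)-5,7-bis(3-methylbut-2-en-1-yl)-3-[(triethylsilyl)oxy]bicyclo[3.2.1]octane-2,9-dione, side chain exo, carbinol epimers | CC(C)=CC[C@@H]1C[C@]2(CC=C(C)C)C(=O)[C@@](C(=O)C(C)C)(C(=O)[C@@]2(O[Si](CC)(CC)CC)C(O)C#CC(C)(C)O[Si](CC)(CC)CC)C1(C)C
F6 | step 6 | trimethyl{[(5R)-4-methyl-2,5-bis(3-methylbut-2-en-1-yl)cyclohexa-1,3-dien-1-yl]oxy}silane (configuration of C7 as in 9) | CC(C)=CC[C@@H]1CC(CC=C(C)C)=C(O[Si](C)(C)C)C=C1C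
F7 | step 14 | 8,8-dimethyl-1-(2-methylpropanoyl)-5,7-bis(3-methylbut-2-en-1-yl)-2,9-dioxo-3-[(triethylsilyl)oxy]bicyclo[3.2.1]octane-3-carbaldehyde, formyl exo | CC(C)=CC[C@@H]1C[C@]2(CC=C(C)C)C(=O)[C@@](C(=O)C(C)C)(C(=O)[C@@]2(O[Si](CC)(CC)CC)C=O)C1(C)C
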